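**Retrosynthetic overview**
1. 15 ⇐ 14 (O-debenzylation) ⇐ 9. The tetralone ring (C1–C2–C3–C4–C4a–C8a) comes from the five-membered ring of an α-methyl-α-vinyl-1-indanone by a one-carbon radical ring expansion (MHAT-initiated Dowd–Beckwith 1,2-acyl shift), which also sets C3 and C2.
2. Enabling feature: the C1 aryl ketone lies 1,3 to the methyl-bearing tertiary carbon C3, and C2 between them carries H and CH3. C2–CH3 therefore maps onto a vinyl group and C3 onto the quaternary α-carbon of an indanone, while the pseudoaxial C4 aryl group (peri C5–H of the dimethoxybenzo ring) shields one face of C3.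
3. 9 ⇐ 7 ⇐ 5 by Pd-catalysed α-vinylation and α-methylation. The quaternary centre is sacrificial, so its configuration does not matter.
4. 5 ⇐ 4 ⇐ 2 + 3. An asymmetric reductive Heck cyclisation of a 2'-bromochalcone sets the only catalyst-controlled stereocentre (future C4), and the chalcone comes from a Claisen–Schmidt condensation.
5. Ring order: five-membered indanone ring (step 3) → transient cyclopropane → six-membered tetralone ring (both in step 6).

Key step: step 6

Remark on the chemistry: the sense of induction of the chiral bisphosphine in step 3 is not predicted here. The ligand antipode that delivers the 3R ketone is to be used (written as (S) for definiteness).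

**Step 1**
Reactants: 1 1-(3,4-dimethoxyphenyl)ethan-1-one (acetoveratrone)
Product: 2 1-(2-bromo-4,5-dimethoxyphenyl)ethan-1-one
Conditions: NBS (1.05 equiv), MeCN, 0 °C → rt, dark
Reagents that add atoms: N-bromosuccinimide, O=C1CCC(=O)N1Br
Why: Electrophilic aromatic bromination under ionic conditions should go to C6, which is para to the 3-methoxy group, because the 4-methoxy group is tied up in conjugation with the acetyl group (the same selectivity as for veratraldehyde).

**Step 2**
Reactants: 2 1-(2-bromo-4,5-dimethoxyphenyl)ethan-1-one; 3 3-(benzyloxy)-4-methoxybenzaldehyde (O-benzylisovanillin)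
Product: 4 (E)-3-[3-(benzyloxy)-4-methoxyphenyl]-1-(2-bromo-4,5-dimethoxyphenyl)prop-2-en-1-one
Conditions: aq NaOH (cat.), EtOH, rt
Reagents that add atoms: none
Why: Claisen–Schmidt aldol condensation of a methyl ketone with a non-enolisable aldehyde, in which E1cB dehydration should give the conjugated (E)-chalcone.

**Step 3**
Reactants: 4 the (E)-2'-bromochalcone
Product: 5 (3R)-3-[3-(benzyloxy)-4-methoxyphenyl]-5,6-dimethoxy-2,3-dihydro-1H-inden-1-one
Conditions: Pd(OAc)2 (5 mol %), (S)-3,5-Xyl-MeO-BIPHEP (6 mol %), HCO2Na, ethylene glycol–DMF, 80 °C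
Reagents that add atoms: none
Why: Intramolecular asymmetric reductive Heck reaction (conjugate hydroarylation, known for 2'-halochalcones → 3-arylindanones), in which oxidative addition into C–Br, enantio-determining insertion of the enone β-carbon within the chiral bisphosphine pocket, and protonation/formate reduction of the Pd enolate close the five-membered ring and set C3 (R) by catalyst control.

**Step 4**
Reactants: 5 the (3R)-3-arylindanone
Product: 7 (2S,3R)-3-[3-(benzyloxy)-4-methoxyphenyl]-5,6-dimethoxy-2-methyl-2,3-dihydro-1H-inden-1-one (2,3-trans), via lithium enolate 6 (not isolated)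
Conditions: LiHMDS (1.05 equiv), THF, −78 °C; MeI, −78 → −20 °C
Reagents that add atoms: iodomethane, CI
Why: Kinetic enolate alkylation (SN2 on MeI), in which only the C2 proton is removed at low temperature and MeI should approach 6 anti to the C3 aryl group to give the trans ketone; this centre is overwritten in step 5.

**Step 5**
Reactants: 7 the (2S,3R)-2-methyl-3-arylindanone
Product: 9 (2S,3R)-3-[3-(benzyloxy)-4-methoxyphenyl]-2-ethenyl-5,6-dimethoxy-2-methyl-2,3-dihydro-1H-inden-1-one (vinyl trans to aryl), via lithium enolate 8 (not isolated)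
Conditions: LiHMDS (1.05 equiv), THF, 0 °C; Pd2(dba)3 (2.5 mol %), P(t-Bu)3 (6 mol %), vinyl bromide, toluene–THF, rt → 40 °C
Reagents that add atoms: vinyl bromide, C=CBr
Why: Palladium-catalysed α-vinylation of a ketone enolate (known for 2-methyl-1-indanones with vinyl bromide), in which C–C reductive elimination on the face anti to the C3 aryl group builds the quaternary carbon, the product has no α-hydrogen so the alkene cannot move into conjugation, and keeping the base limiting leaves C3–H untouched.

**Step 6**
Reactants: 9 the α-methyl-α-vinylindanone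
Product: 14 (2S,3R,4R)-4-[3-(benzyloxy)-4-methoxyphenyl]-6,7-dimethoxy-2,3-dimethyl-3,4-dihydronaphthalen-1(2H)-one, via secondary alkyl radical 10 (not isolated), via cyclopropyloxy radical 11 (not isolated), via tertiary C3 radical 12 (not isolated), via tetralone C2-epimer mixture 13 (not isolated)
Conditions: Mn(dpm)3 (15 mol %), PhSiH3, t-BuOOH, degassed i-PrOH (0.01 M), rt; then DBU (20 mol %), rt
Reagents that add atoms: none
Why: Mn–H formed from Mn(dpm)3 and PhSiH3 delivers H• to the CH2 terminus of the vinyl group (Markovnikov MHAT) to give the secondary radical 10, which adds to the adjacent C1 carbonyl carbon to give the cyclopropyloxy radical 11, whose endocyclic C1–C(quaternary) bond then breaks (β-scission, net 1,2-acyl shift), so that the five-membered ring grows to the six-membered ring and the tertiary radical 12 left at C3 takes a second H• from Mn–H. The closest known reaction type is the Dowd–Beckwith one-carbon ring expansion, established for 1-indanone → 1-tetralone systems under tin hydride conditions and, in its MHAT-initiated form, for α-alkenyl cycloalkanones; in polar terms it joins two electrophilic carbons (a Markovnikov carbon and a carbonyl carbon), which only the radical manifold allows. The only ring closed is the transient cyclopropane of 11 (3-exo-trig on C=O); the tetralone ring is not closed as such but arises from the indanone ring by insertion of the CH(CH3) carbon between C1 and the old α-carbon. C3 is set by substrate control from C4: the C4 aryl group stands pseudoaxial to avoid the peri C5–H and covers one face of 12, so H• should enter anti to it along the axial trajectory and leave the C3 methyl group equatorial and cis to the aryl group. C2 is set under thermodynamic control by DBU, because in 14 the C2 methyl group is equatorial whereas its epimer would place it 1,3-diaxial to the C4 aryl group; C4 itself is not touched and the quaternary centre of 9 is erased, so both C2 epimers of 9 converge on 14. The step needs the acyl shift to outrun direct H-transfer to 10 and needs endocyclic instead of exocyclic β-scission of 11: high dilution with a low stationary Mn–H concentration secures the first, and the methyl group on the α-carbon (secondary → tertiary radical) together with the release of indanone ring strain secures the second.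

**Step 7**
Reactants: 14 the O-benzyl tetralone
Product: 15 (2S,3R,4R)-4-(3-hydroxy-4-methoxyphenyl)-6,7-dimethoxy-2,3-dimethyl-3,4-dihydronaphthalen-1(2H)-one (target, CNP0170223.1)
Conditions: H2 (1 atm), 10 % Pd/C, EtOAc–EtOH, rt
Reagents that add atoms: none
Why: Catalytic hydrogenolysis of the benzyl aryl ether, in which the electron-rich aryl ketone and the three stereocentres should stay untouched at 1 atm because no acid or base is present.

**Compound list**
1 | 1-(3,4-dimethoxyphenyl)ethan-1-one | CC(=O)c1ccc(OC)c(OC)c1 | starting material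
2 | 1-(2-bromo-4,5-dimethoxyphenyl)ethan-1-one | CC(=O)c1cc(OC)c(OC)cc1Br | intermediate
3 | 3-(benzyloxy)-4-methoxybenzaldehyde | COc1ccc(C=O)cc1OCc1ccccc1 | starting material
4 | (E)-3-[3-(benzyloxy)-4-methoxyphenyl]-1-(2-bromo-4,5-dimethoxyphenyl)prop-2-en-1-one | COc1ccc(/C=C/C(=O)c2cc(OC)c(OC)cc2Br)cc1OCc1ccccc1 | intermediate
5 | (3R)-3-[3-(benzyloxy)-4-methoxyphenyl]-5,6-dimethoxyindan-1-one | COc1ccc([C@@H]2c3cc(OC)c(OC)cc3C(=O)C2)cc1OCc1ccccc1 | intermediate
6 | lithium enolate of 5 (C3 unchanged) | COc1ccc([C@@H]2c3cc(OC)c(OC)cc3C(O[Li])=C2)cc1OCc1ccccc1 | intermediate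
7 | (2S,3R)-3-[3-(benzyloxy)-4-methoxyphenyl]-5,6-dimethoxy-2-methylindan-1-one (trans) | COc1ccc([C@@H]2c3cc(OC)c(OC)cc3C(=O)[C@H]2C)cc1OCc1ccccc1 | intermediate
8 | lithium enolate of 7 (C3 unchanged) | COc1ccc([C@@H]2c3cc(OC)c(OC)cc3C(O[Li])=C2C)cc1OCc1ccccc1 | intermediate
9 | (2S,3R)-3-[3-(benzyloxy)-4-methoxyphenyl]-2-ethenyl-5,6-dimethoxy-2-methylindan-1-one | COc1ccc([C@@H]2c3cc(OC)c(OC)cc3C(=O)[C@@]2(C)C=C)cc1OCc1ccccc1 | intermediate
10 | secondary radical, 1-(1-oxoindan-2-yl)ethyl type | COc1ccc([C@@H]2c3cc(OC)c(OC)cc3C(=O)[C@@]2(C)[CH]C)cc1OCc1ccccc1 | intermediate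
11 | cyclopropyloxy radical (cyclopropane fused on C1–C2 of the indane) | COc1ccc([C@@H]2c3cc(OC)c(OC)cc3C3([O])C(C)C23C)cc1OCc1ccccc1 | intermediate
12 | ring-expanded tertiary radical at C3 of the tetralone | COc1ccc([C@@H]2c3cc(OC)c(OC)cc3C(=O)C(C)[C]2C)cc1OCc1ccccc1 | intermediate
13 | (3R,4R)-O-benzyl tetralone, mixture of C2 epimers | COc1ccc([C@@H]2c3cc(OC)c(OC)cc3C(=O)C(C)[C@@H]2C)cc1OCc1ccccc1 | intermediate
14 | (2S,3R,4R)-4-[3-(benzyloxy)-4-methoxyphenyl]-6,7-dimethoxy-2,3-dimethyl-3,4-dihydronaphthalen-1(2H)-one | COc1ccc([C@@H]2c3cc(OC)c(OC)cc3C(=O)[C@@H](C)[C@@H]2C)cc1OCc1ccccc1 | intermediate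
15 | (2S,3R,4R)-4-(3-hydroxy-4-methoxyphenyl)-6,7-dimethoxy-2,3-dimethyl-3,4-dihydronaphthalen-1(2H)-one | COc1ccc([C@@H]2c3cc(OC)c(OC)cc3C(=O)[C@@H](C)[C@@H]2C)cc1O | target

**Total step count:** 7. **Longest linear sequence:** 7 (1 → 15).

**Steps most likely to fail**

**Step 6.**
- Risk: hydrogen transfer to the secondary radical may occur before the acyl shift.
- Risk: at the tertiary radical stage, a 1,2-aryl migration or back-transfer of the C4 hydrogen may intervene.
- Risk: facial discrimination in the last hydrogen transfer may be weak.
- Fallback (sets out from 7, returns at 14): the same carbon radical is made without a metal hydride, so that the hydrogen donor can be dosed.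
- Enolate 8 is added to acetaldehyde at −78 °C (aldol addition) to give the β-hydroxy ketone 3-aryl-2-(1-hydroxyethyl)-2-methylindan-1-one F1.
- 1,1'-Thiocarbonyldiimidazole under neutral conditions converts F1 into the O-(imidazol-1-ylthiocarbonyl) derivative F2.
- Syringe-pump addition of Bu3SnH/AIBN in refluxing benzene, followed by DBU, should lead to 14. This is the classical tin-hydride Dowd–Beckwith expansion with Barton–McCombie-type radical generation. The sequence also bypasses step 5.

**Step 5.**
- Risk: C–C reductive elimination may be slow at the fully substituted enolate carbon next to the C3 aryl group.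
- Risk: base may erode the configuration at C3.
- Fallback (sets out from 7, returns at 9): the two carbons are transferred as an electrophilic alkyne without palladium.
- The potassium enolate of 7 is treated with TMS-ethynylbenziodoxolone/TBAF at −78 °C (electrophilic α-alkynylation with a hypervalent iodine reagent) to give the α-ethynyl-α-methylindanone F3.
- Lindlar semihydrogenation of F3 should give 9.

**Step 3.**
- Risk: enantio-induction may be insufficient.
- Risk: β-hydride elimination to the indenone, or hydrodebromination, may compete.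
- Fallback (sets out from 4, returns at 5): the aryl halide is turned into an aryl nucleophile.
- Miyaura borylation (B2pin2, KOAc, Pd(dppf)Cl2) gives the 2'-(pinacolboryl)chalcone F4.
- A rhodium(I)/chiral phosphoramidite- or chiral-diene-catalysed intramolecular asymmetric 1,4-addition (aq K3PO4, toluene) should then give 5.

**Further compounds**
F1 | step 6 | (2R,3R)-3-[3-(benzyloxy)-4-methoxyphenyl]-2-(1-hydroxyethyl)-5,6-dimethoxy-2-methylindan-1-one (carbinol centre undefined) | COc1ccc([C@@H]2c3cc(OC)c(OC)cc3C(=O)[C@@]2(C)C(C)O)cc1OCc1ccccc1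
F2 | step 6 | O-(imidazol-1-ylthiocarbonyl) derivative of F1 | COc1ccc([C@@H]2c3cc(OC)c(OC)cc3C(=O)[C@@]2(C)C(C)OC(=S)n2ccnc2)cc1OCc1ccccc1
F3 | step 5 | (3R)-3-[3-(benzyloxy)-4-methoxyphenyl]-2-ethynyl-5,6-dimethoxy-2-methylindan-1-one (ethynyl trans to aryl) | COc1ccc([C@@H]2c3cc(OC)c(OC)cc3C(=O)[C@@]2(C)C#C)cc1OCc1ccccc1
F4 | step 3 | (E)-3-[3-(benzyloxy)-4-methoxyphenyl]-1-[4,5-dimethoxy-2-(4,4,5,5-tetramethyl-1,3,2-dioxaborolan-2-yl)phenyl]prop-2-en-1-one | COc1ccc(/C=C/C(=O)c2cc(OC)c(OC)cc2B2OC(C)(C)C(C)(C)O2)cc1OCc1ccccc1
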